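The readings were computed with constants of no real substance.

Temperature was the thread I followed, since the two earlier runs differ in it and the three flasks are set apart by it.

all flasks: left-handed substrate 0.47 M; right-handed substrate 0.47 M

| charge | solid reagent | temperature | remark | time |
|---|---|---|---|---|
| noon | 0.66 M | −40 °C | run made earlier |  |
| summer | 1 M | −5 °C | run made earlier |  |
| south | 0.470 M | 25 °C |  | 12 min |
| north | 0.470 M | −5 °C |  | 12 min |
| south-west | 0.470 M | −35 °C |  | 12 min |

| run | time / min | left-handed product / % | right-handed product / % |
|---|---|---|---|
| noon | 80.0 | 0.2 | 0.4 |
| noon | 150 | 1.1 | 0 |
| noon | 240 | 3.4 | 0.5 |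
| noon | 300 | 4.2 | 0.1 |
| summer | 4.00 | 0 | 0 |
| summer | 8.00 | 0.5 | 0 |
| summer | 20.0 | 2.4 | 0.5 |
| summer | 50.0 | 8.2 | 1.8 |

(readings scatter by 0.5 percentage points)

- the flask with the highest excess of left-handed product over right-handed product ("all alike" if they lie within 1.5 percentage points) (south / north / south-west / all alike)
- excess of left-handed product over right-handed product at the end, south
- excess of left-handed product over right-handed product at the end, north
- excess of left-handed product over right-handed product at the end, south-west

- partner is single-handed; left-handed substrate and right-handed substrate are mirror images of each other, charged as a racemate, each of them at the stated concentration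
- solid, in amounts per volume of the solution: solid reagent
- the numbers in the tables scatter with a standard deviation of 0.5 percentage points
- at the start none of the solid reagent is in solution
- an excess is below zero if the other one leads
- the handed part of partner does not stay in what it makes, so the products of the two hands are mirror images too

I took the excess as (L−R)/(L+R), with L and R the left-handed and right-handed product, so it follows from the selectivity factor s = L/R. Summing each column, the right-handed product came to 1.00 % in the noon run and 2.30 % in the summer run, so I read s = 8.90 at −40 °C and 4.83 at −5 °C. I joined these two ends by a straight line of ln s against inverse temperature, taking the difference as one of temperature, though the two runs also differ in solid reagent charged (0.66 M against 1 M). Its slope times the gas constant came to 9.09 kJ mol⁻¹: the gap ΔE, the activation energy of the route to right-handed product minus that of the route to left-handed product. Carried along the line, it gave excesses of 52.4 % for south, 65.7 % for north and 77.9 % for south-west.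

But the noon sum is built from 4 readings, and such a sum scatters by 1 percentage point, as much as the sum itself. Propagated, that puts 16.2 kJ mol⁻¹ on the gap, larger than the gap. I could not compute this away, so my numbers stayed soft.

Might the excess drift with time? In the summer run L/R read 4.80 at 20.0 min and 4.56 at 50.0 min, and the flasks stop sooner. I kept north's figure, but south is warmer than both earlier runs, so there I was extrapolating.

The forecast gives the same figures: 52 %, 66 %, 78 %, with south-west highest. “The coldest flask wins, though its product is barely measurable.”

South-west does lead, at 90.0 %, with north at 73.0 % and south at 42.7 %. South-west holds 0.0648 % left-handed product at 12.0 min, less than the scatter of one reading. From north to south-west my gap promised a rise of 0.514 in ln s. The two excesses give 1.09, and the uncertainty I had put on the gap allows ±0.915 there.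

    partner + left-handed substrate → left-handed product (k = 0.0110 M⁻¹ s⁻¹, Ea = 51.0 kJ mol⁻¹)
    partner + right-handed substrate → right-handed product (k = 0.00400 M⁻¹ s⁻¹, Ea = 70.0 kJ mol⁻¹)
    solid reagent ⇌ partner, rate k3*(cs3 - [partner]) while solid is left; crystals form when [partner] > cs3 (solubility = 0.150 M, k = 6.30 × 10⁻⁴ s⁻¹)
    partner → decomposed reagent (k = 0.00110 s⁻¹, Ea = 93.0 kJ mol⁻¹)
    left-handed product ⇌ right-handed product (k = 1.10 × 10⁻⁴ s⁻¹, Ea = 84.0 kJ mol⁻¹)
    (constants at 25 °C)

For the flask like south-west but run at −10 °C, I started from north's excess and applied the gap across the small step in temperature, which gave 74.7 %. The computed flask gives 76.6 %.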